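The three oxygens of ring A are not equivalent. The lactone oxygen O1 sits on C8a, wedged between the acyl-bearing C8 and C4a, while the oxygens on C5 and C7 are free phenols. Ring A is therefore built rather than functionalised. A 3-ethoxy-4-alkylcyclobutenone that already carries the C4 stereocentre, its phenyl group and the C2–C3 ester arm is heated with a siloxyalkyne bearing a masked acetyl group. One operation forms C8a–C8 and C6–C7, closes the benzene ring and leaves the sole free hydroxyl on C8a, with C5 an ethyl ether and C7 a silyl ether, so lactonisation has one possible outcome. C4 stems from a desymmetrised 3-phenylglutarate and is a bystander.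

Key step: step 6

Assumption: the sense of induction in step 1 is assigned by analogy with other 3-substituted glutaric anhydrides; the sign of rotation of 2 is to be compared with that of the known half-ester before step 2, and the pseudoenantiomeric (DHQD)2AQN is to be used instead should the sense be opposite.

Step 1
Reactants: 1 3-phenylglutaric anhydride
Product: 2 (3R)-5-methoxy-5-oxo-3-phenylpentanoic acid (monomethyl (R)-3-phenylglutarate)
Conditions: (DHQ)2AQN (hydroquinine anthraquinone-1,4-diyl diether, 20 mol %), MeOH (10 equiv), Et2O, −40 °C; aq. HCl wash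
Reagents that add atoms: methanol, CO
Why: Alkaloid-catalysed desymmetrising alcoholysis of a prochiral cyclic anhydride, in which the quinuclidine nitrogen delivers methanol by general-base catalysis to one of the two enantiotopic carbonyl groups inside the chiral pocket and thereby sets the future C4 as (R) in 2, with recrystallisation of the 1-phenylethylammonium salt available to raise the enantiopurity.

Step 2
Reactants: 2 (3R)-5-methoxy-5-oxo-3-phenylpentanoic acid
Product: 3 methyl (3S)-5-chloro-5-oxo-3-phenylpentanoate (same spatial arrangement; the descriptor changes by priority only)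
Conditions: (COCl)2, DMF (cat.), CH2Cl2, 0 °C → rt; evaporate, use crude
Reagents that add atoms: oxalyl chloride, O=C(Cl)C(=O)Cl
Why: Acid chloride formation through a Vilsmeier-type activation, run cold and without distillation so that chloride and methoxy cannot change places between the two termini through a cyclic acyloxonium ion, a process that would racemise a desymmetrised glutarate.

Step 3
Reactants: 3 methyl (3S)-5-chloro-5-oxo-3-phenylpentanoate; 4 ethoxyacetylene
Product: 6 methyl (3S)-3-(2-ethoxy-4-oxocyclobut-2-en-1-yl)-3-phenylpropanoate (both epimers at the ring carbon), via alkylketene 5 (not isolated)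
Conditions: 4 (3 equiv, solution in hexanes), Et3N (slow addition), Et2O, 0 °C → rt; chromatography on Et3N-deactivated silica
Reagents that add atoms: none
Why: Dehydrochlorination gives alkylketene 5, which excess ethoxyacetylene should intercept in a ketene–alkoxyalkyne [2+2] cycloaddition in which the unsubstituted nucleophilic alkyne carbon bonds to the ketene carbonyl carbon, placing ethoxy on ring C3 and the side chain on ring C4 of the cyclobutenone, while the new ring stereocentre is uncontrolled and irrelevant because it becomes sp2 in step 6.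

Step 4
Reactants: 7 ethyl (S)-lactate
Product: 8 ethyl (2S)-2-(tert-butyldimethylsilyloxy)propanoate
Conditions: t-BuMe2SiCl, imidazole, CH2Cl2, rt
Reagents that add atoms: tert-butyldimethylsilyl chloride, CC(C)(C)[Si](C)(C)Cl
Why: Imidazole-promoted O-silylation of a secondary alcohol, which touches no bond at the stereocentre.

Step 5
Reactants: 8 ethyl (2S)-2-(tert-butyldimethylsilyloxy)propanoate
Product: 10 tert-butyldimethyl{[(2S)-4-(triisopropylsilyloxy)but-3-yn-2-yl]oxy}silane, via lithium ynolate 9 (not isolated)
Conditions: CH2Br2, lithium 2,2,6,6-tetramethylpiperidide, THF, −78 °C, then 8; n-BuLi, −78 °C → rt; i-Pr3SiCl, 0 °C → rt; rapid filtration through deactivated silica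
Reagents that add atoms: dibromomethane, BrCBr; triisopropylsilyl chloride, CC(C)[Si](Cl)(C(C)C)C(C)C
Why: Kowalski ester homologation, in which addition of LiCHBr2 to the ester and bromine–lithium exchange trigger a 1,2-shift of the silyloxyethyl group with retention to give ynolate 9, which the bulky chlorosilane captures on oxygen, any erosion at the carbinol carbon being harmless because step 9 erases that centre.

Step 6
Reactants: 6 methyl (3S)-3-(2-ethoxy-4-oxocyclobut-2-en-1-yl)-3-phenylpropanoate; 10 tert-butyldimethyl{[(2S)-4-(triisopropylsilyloxy)but-3-yn-2-yl]oxy}silane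
Product: 15 methyl (3R)-3-{3-[(1S)-1-(tert-butyldimethylsilyloxy)ethyl]-6-ethoxy-2-hydroxy-4-(triisopropylsilyloxy)phenyl}-3-phenylpropanoate, via vinylketene 11 (not isolated), via 4-vinylcyclobutenone 12 (not isolated), via dienylketene 13 (not isolated), via cyclohexadienone 14 (not isolated)
Conditions: 6 (1 equiv), 10 (1.5 equiv), toluene (0.5 M), argon, sealed tube, 80 → 110 °C
Reagents that add atoms: none
Why: This is a Danheiser benzannulation, the known union of a cyclobutenone with a siloxyalkyne: conrotatory 4π opening of either ring epimer of 6, with the alkyl chain turning outward, gives vinylketene 11, and its ketene unit adds to 10 in a [2+2] cycloaddition that forms C8a–C8 and C6–C7 (12). A second 4π opening gives dienylketene 13, and ring A closes by disrotatory 6π electrocyclisation that rejoins C8a to C4a, after which dienone 14 tautomerises to phenol 15. The selectivity required is the orientation of the [2+2], and it is secured by the siloxy group, which makes the carbon-substituted alkyne terminus the nucleophile that attacks the ketene carbonyl carbon, so the masked acetyl group lands on C8 and the silyloxy group on C7. No lasting stereocentre is formed: the ring stereocentres of 12 and 14 disappear on aromatisation, and C4 and the carbinol carbon take no part under neutral thermal conditions. The former cyclobutenone carbonyl emerges as the only free hydroxyl, on C8a, between the two carbon substituents. Early closure of part of 15 to lactone 16 in the hot solution would be harmless, since step 7 takes both to 16.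

Step 7
Reactants: 15 methyl (3R)-3-{3-[(1S)-1-(tert-butyldimethylsilyloxy)ethyl]-6-ethoxy-2-hydroxy-4-(triisopropylsilyloxy)phenyl}-3-phenylpropanoate
Product: 16 (4R)-8-[(1S)-1-(tert-butyldimethylsilyloxy)ethyl]-5-ethoxy-4-phenyl-7-(triisopropylsilyloxy)chroman-2-one
Conditions: DBU (1,8-diazabicyclo[5.4.0]undec-7-ene, 10 mol %), 4 Å molecular sieves, toluene, 80 °C
Reagents that add atoms: none
Why: Lactonisation by intramolecular transesterification, in which only the C8a hydroxyl is free and ortho to the side chain, the C4 phenyl and C5 ethoxy groups press the ester against it in the manner of a trimethyl lock, the sieves take up methanol, and an amidine base replaces the usual acid so that the ortho-hydroxybenzylic silyl ether cannot ionise towards an ortho-quinone methide.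

Step 8
Reactants: 16 (4R)-8-[(1S)-1-(tert-butyldimethylsilyloxy)ethyl]-5-ethoxy-4-phenyl-7-(triisopropylsilyloxy)chroman-2-one
Product: 17 (4R)-5-ethoxy-7-hydroxy-8-[(1S)-1-hydroxyethyl]-4-phenylchroman-2-one
Conditions: Bu4NF (3 equiv), AcOH (3 equiv), THF, 0 °C → rt
Reagents that add atoms: none
Why: Fluoride-mediated cleavage of both silyl ethers, buffered with acetic acid so that the medium stays near neutral, the aryl lactone is not opened and the electron-rich benzylic alcohol is not ionised.

Step 9
Reactants: 17 (4R)-5-ethoxy-7-hydroxy-8-[(1S)-1-hydroxyethyl]-4-phenylchroman-2-one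
Product: 18 (4R)-8-acetyl-5-ethoxy-7-hydroxy-4-phenylchroman-2-one
Conditions: Dess–Martin periodinane (1.2 equiv), NaHCO3, CH2Cl2, 0 °C → rt
Reagents that add atoms: none
Why: Dess–Martin oxidation of a hindered secondary alcohol proceeds by ligand exchange at iodine and needs no benzylic cation or radical, so that, unlike a quinone oxidant that could dehydrogenate C3–C4 to the coumarin, it should leave the doubly benzylic C4–H alone, while the meta-oxygenated phenol has no easy path to a quinone.

Step 10
Reactants: 18 (4R)-8-acetyl-5-ethoxy-7-hydroxy-4-phenylchroman-2-one; 19 3,4-dimethoxybenzaldehyde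
Product: 20 (4R)-8-[(2E)-3-(3,4-dimethoxyphenyl)prop-2-enoyl]-5-ethoxy-7-hydroxy-4-phenylchroman-2-one
Conditions: 19 (1.2 equiv), BF3·OEt2 (2 equiv), 1,4-dioxane, rt
Reagents that add atoms: none
Why: Lewis acid-promoted Claisen–Schmidt condensation, a variant known to tolerate aryl esters, is chosen because hydroxide would open the lactone and allow flavanone-type ring closure, whereas BF3 enolises the ketone, the aldol dehydrates to the conjugated E-enone, and a lactone opened by the water released can only reclose on O1 because C5 is still an ether.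

Step 11
Reactants: 20 (4R)-8-[(2E)-3-(3,4-dimethoxyphenyl)prop-2-enoyl]-5-ethoxy-7-hydroxy-4-phenylchroman-2-one
Product: 21 (4R)-8-[(2E)-3-(3,4-dihydroxyphenyl)prop-2-enoyl]-5,7-dihydroxy-4-phenylchroman-2-one (CNP0187838.1)
Conditions: BBr3 (8 equiv), CH2Cl2, −78 → 0 °C; poured onto ice-water, EtOAc extraction, no alcohol in the work-up
Reagents that add atoms: none
Why: Boron tribromide ether cleavage, routine for methoxychalcones and alkoxy-4-arylchromanones, removes the two methyl groups and the ethyl group in one operation, and the acyl group should stay on O1 because direct transfer to the C5 oxygen would need a bridged tetrahedral intermediate with aromatic C4a as bridgehead, so that only ring opening, which the cold alcohol-free quench avoids, could move it.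

Compound list
1 | 3-phenylglutaric anhydride | O=C1CC(c2ccccc2)CC(=O)O1 | starting material
2 | (3R)-5-methoxy-5-oxo-3-phenylpentanoic acid | COC(=O)C[C@H](c1ccccc1)CC(=O)O | intermediate
3 | methyl (3S)-5-chloro-5-oxo-3-phenylpentanoate | COC(=O)C[C@H](c1ccccc1)CC(=O)Cl | intermediate
4 | ethoxyacetylene | C#COCC | starting material
5 | methyl (3S)-5-oxo-3-phenylpent-4-enoate (alkylketene) | COC(=O)C[C@H](c1ccccc1)C=C=O | intermediate
6 | methyl (3S)-3-(2-ethoxy-4-oxocyclobut-2-en-1-yl)-3-phenylpropanoate, epimers at the ring carbon | COC(=O)C[C@H](c1ccccc1)C1C(=O)C=C1OCC | intermediate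
7 | ethyl (S)-lactate | C[C@H](O)C(=O)OCC | starting material
8 | ethyl (2S)-2-(tert-butyldimethylsilyloxy)propanoate | C[C@H](O[Si](C)(C)C(C)(C)C)C(=O)OCC | intermediate
9 | lithium (3S)-3-(tert-butyldimethylsilyloxy)but-1-yn-1-olate | C[C@H](O[Si](C)(C)C(C)(C)C)C#C[O-].[Li+] | intermediate
10 | tert-butyldimethyl{[(2S)-4-(triisopropylsilyloxy)but-3-yn-2-yl]oxy}silane | C[C@H](O[Si](C)(C)C(C)(C)C)C#CO[Si](C(C)C)(C(C)C)C(C)C | intermediate
11 | methyl (3S,4Z)-5-ethoxy-7-oxo-3-phenylhepta-4,6-dienoate (vinylketene) | COC(=O)C[C@H](c1ccccc1)/C=C(OCC)/C=C=O | intermediate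
12 | methyl (3S,4Z)-5-{3-[(1S)-1-(tert-butyldimethylsilyloxy)ethyl]-4-oxo-2-(triisopropylsilyloxy)cyclobut-2-en-1-yl}-5-ethoxy-3-phenylpent-4-enoate, epimers at the ring carbon | COC(=O)C[C@H](c1ccccc1)/C=C(OCC)/C1C(=O)C([C@H](C)O[Si](C)(C)C(C)(C)C)=C1O[Si](C(C)C)(C(C)C)C(C)C | intermediate
13 | methyl (3S,4Z,6E)-8-[(1S)-1-(tert-butyldimethylsilyloxy)ethyl]-5-ethoxy-9-oxo-3-phenyl-7-(triisopropylsilyloxy)nona-4,6,8-trienoate (dienylketene) | COC(=O)C[C@H](c1ccccc1)/C=C(OCC)/C=C(O[Si](C(C)C)(C(C)C)C(C)C)\C([C@H](C)O[Si](C)(C)C(C)(C)C)=C=O | intermediate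
14 | methyl (3S)-3-{5-[(1S)-1-(tert-butyldimethylsilyloxy)ethyl]-2-ethoxy-6-oxo-4-(triisopropylsilyloxy)cyclohexa-2,4-dien-1-yl}-3-phenylpropanoate, epimers at the ring carbon | COC(=O)C[C@H](c1ccccc1)C1C(=O)C([C@H](C)O[Si](C)(C)C(C)(C)C)=C(O[Si](C(C)C)(C(C)C)C(C)C)C=C1OCC | intermediate
15 | methyl (3R)-3-{3-[(1S)-1-(tert-butyldimethylsilyloxy)ethyl]-6-ethoxy-2-hydroxy-4-(triisopropylsilyloxy)phenyl}-3-phenylpropanoate | COC(=O)C[C@H](c1ccccc1)c1c(OCC)cc(O[Si](C(C)C)(C(C)C)C(C)C)c([C@H](C)O[Si](C)(C)C(C)(C)C)c1O | intermediate
16 | (4R)-8-[(1S)-1-(tert-butyldimethylsilyloxy)ethyl]-5-ethoxy-4-phenyl-7-(triisopropylsilyloxy)chroman-2-one | O=C1C[C@H](c2ccccc2)c2c(OCC)cc(O[Si](C(C)C)(C(C)C)C(C)C)c([C@H](C)O[Si](C)(C)C(C)(C)C)c2O1 | intermediate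
17 | (4R)-5-ethoxy-7-hydroxy-8-[(1S)-1-hydroxyethyl]-4-phenylchroman-2-one | O=C1C[C@H](c2ccccc2)c2c(OCC)cc(O)c([C@H](C)O)c2O1 | intermediate
18 | (4R)-8-acetyl-5-ethoxy-7-hydroxy-4-phenylchroman-2-one | O=C1C[C@H](c2ccccc2)c2c(OCC)cc(O)c(C(C)=O)c2O1 | intermediate
19 | 3,4-dimethoxybenzaldehyde | COc1ccc(C=O)cc1OC | starting material
20 | (4R)-8-[(2E)-3-(3,4-dimethoxyphenyl)prop-2-enoyl]-5-ethoxy-7-hydroxy-4-phenylchroman-2-one | O=C1C[C@H](c2ccccc2)c2c(OCC)cc(O)c(C(=O)/C=C/c3ccc(OC)c(OC)c3)c2O1 | intermediate
21 | (4R)-8-[(2E)-3-(3,4-dihydroxyphenyl)prop-2-enoyl]-5,7-dihydroxy-4-phenylchroman-2-one | O=C1C[C@H](c2ccccc2)c2c(O)cc(O)c(C(=O)/C=C/c3ccc(O)c(O)c3)c2O1 | target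

Total step count: 11. Longest linear sequence: 9 steps (steps 1–3 and 6–11, from 3-phenylglutaric anhydride). The alkyne arm takes 2 steps (4 and 5).

Steps most likely to fail

Step 6.
- What may go wrong: the vinylogous-ester resonance of 6 may slow the first electrocyclic opening. Thermal decay of the siloxyalkyne, self-condensation of the ketene, or inward rotation followed by a 1,5-hydrogen shift could then outrun the capture.
- Fallback (from 2 and 10, back at 15): the same vinylketene 11 is made by base at room temperature instead of by heat.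
- Half-ester 2 is activated with 1,1'-carbonyldiimidazole and extended with Mg(O2CCH2CO2CH2CH=CH2)2 (Masamune–Brooks reaction) to 1-allyl 7-methyl (5R)-3-oxo-5-phenylheptanedioate F1.
- Triethyl orthoformate with catalytic p-toluenesulfonic acid gives the enol ether 1-allyl 7-methyl (2E,5R)-3-ethoxy-5-phenylhept-2-enedioate F2.
- Pd(PPh3)4 and morpholine remove the allyl group to give (2E,5R)-3-ethoxy-7-methoxy-7-oxo-5-phenylhept-2-enoic acid F3.
- 1-Chloro-N,N,2-trimethylprop-1-en-1-amine converts this acid under neutral conditions into methyl (3R,5E)-7-chloro-5-ethoxy-7-oxo-3-phenylhept-5-enoate F4.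
- Slow addition of Et3N to F4 and 10 in toluene effects 1,4-dehydrochlorination to 11, which is trapped as 12. Warming to 80 °C carries 12 through 13 and 14 to 15.

Step 10.
- What may go wrong: sluggish enolisation of the hindered, hydrogen-bonded ketone, opening of the lactone by the water released, or conjugate closure of the C7 hydroxyl onto the new enone.
- Fallback (from 18 and 19, back at 20): the enol component is preformed, and carbon–carbon bond formation is separated from dehydration.
- Me3SiOTf and Et3N in CH2Cl2 at 0 °C convert 18 into (4R)-5-ethoxy-4-phenyl-7-(trimethylsilyloxy)-8-[1-(trimethylsilyloxy)ethenyl]chroman-2-one F5.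
- Mukaiyama aldol addition of F5 to 19 with BF3·OEt2 at −78 °C and aqueous work-up give (4R)-8-[3-(3,4-dimethoxyphenyl)-3-hydroxypropanoyl]-5-ethoxy-7-hydroxy-4-phenylchroman-2-one F6 (both carbinol epimers).
- Catalytic p-toluenesulfonic acid in warm toluene dehydrates this electron-rich benzylic alcohol to 20.

Step 11.
- What may go wrong: acyl–oxygen cleavage of the lactone by the boron halide followed by unselective reclosure once the C5 oxygen is free, addition of HBr to the enone or acid-induced ring closure of the C7 hydroxyl onto it, incomplete de-ethylation, or erosion at C4 by reversible ipso-protonation of the electron-rich ring.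
- Fallback (from 18, back at 21): the hard ether cleavage is moved to a stage at which no enone or catechol exists.
- BBr3 in CH2Cl2 de-ethylates the robust ketone 18 to (4R)-8-acetyl-5,7-dihydroxy-4-phenylchroman-2-one F7.
- The last step then becomes a protecting-group-free, acid-promoted Claisen–Schmidt condensation of F7 with commercial 3,4-dihydroxybenzaldehyde (BF3·OEt2 or dry HCl in 1,4-dioxane), as practised for polyhydroxychalcones. This gives 21 directly.

Further compounds
F1 | step 6 | 1-allyl 7-methyl (5R)-3-oxo-5-phenylheptanedioate | COC(=O)C[C@H](c1ccccc1)CC(=O)CC(=O)OCC=C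
F2 | step 6 | 1-allyl 7-methyl (2E,5R)-3-ethoxy-5-phenylhept-2-enedioate | COC(=O)C[C@H](c1ccccc1)C/C(OCC)=C\C(=O)OCC=C
F3 | step 6 | (2E,5R)-3-ethoxy-7-methoxy-7-oxo-5-phenylhept-2-enoic acid | COC(=O)C[C@H](c1ccccc1)C/C(OCC)=C\C(=O)O
F4 | step 6 | methyl (3R,5E)-7-chloro-5-ethoxy-7-oxo-3-phenylhept-5-enoate | COC(=O)C[C@H](c1ccccc1)C/C(OCC)=C\C(=O)Cl
F5 | step 10 | (4R)-5-ethoxy-4-phenyl-7-(trimethylsilyloxy)-8-[1-(trimethylsilyloxy)ethenyl]chroman-2-one | O=C1C[C@H](c2ccccc2)c2c(OCC)cc(O[Si](C)(C)C)c(C(=C)O[Si](C)(C)C)c2O1
F6 | step 10 | (4R)-8-[3-(3,4-dimethoxyphenyl)-3-hydroxypropanoyl]-5-ethoxy-7-hydroxy-4-phenylchroman-2-one, both carbinol epimers | O=C1C[C@H](c2ccccc2)c2c(OCC)cc(O)c(C(=O)CC(O)c3ccc(OC)c(OC)c3)c2O1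
F7 | step 11 | (4R)-8-acetyl-5,7-dihydroxy-4-phenylchroman-2-one | O=C1C[C@H](c2ccccc2)c2c(O)cc(O)c(C(C)=O)c2O1
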